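The lavandulyl chain is disconnected at its junction with ring A: the C-1''–C-2'' bond and the ring A oxygen ortho to C-3' are traced to a 3-prenyl-3,4-dihydrocoumarin whose lactone carbonyl carbon is the future isopropenyl carbon C-8''. A single carbene-catalysed (4+2) annulation between an ortho-quinone methide, released from a bis-MOM 2-(tosylmethyl)phenol, and the azolium enolate of 1-(5-methylhex-4-enoyl)imidazole forms that bond, closes the lactone and sets C-2'' as R. The lactone is then converted into the isopropenyl group; ring A, made symmetric by three MOM ethers, is lithiated and acylated with the ring B cinnamoyl Weinreb amide, and the acetals are removed.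

Key step: step 5

Assumption: which enantiomer of the aminoindanol-derived triazolium salt gives the 3R lactone is settled by a trial run with correlation at 8; the (5aS,10bR) salt is written, and its mirror image would be substituted if the sense proved opposite.
Assumption: the acyl azolium and azolium enolate of step 5 exist only bound to the catalyst and turn over; they are treated as states of the catalyst and described in that step.

Step 1
Reactants: 1 2,4,6-trihydroxybenzaldehyde
Product: 2 2-hydroxy-4,6-bis(methoxymethoxy)benzaldehyde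
Conditions: MOMCl (2.1 equiv), iPr2NEt (2.5 equiv), CH2Cl2, 0 °C → rt
Reagents that add atoms: chloromethyl methyl ether (MOMCl), COCCl
Why: Williamson-type O-alkylation of the two non-chelated phenols, the hydroxyl ortho to the formyl group being held in a hydrogen bond to the carbonyl so that it should stay free with two equivalents of MOMCl.

Step 2
Reactants: 2 2-hydroxy-4,6-bis(methoxymethoxy)benzaldehyde
Product: 3 2-(hydroxymethyl)-3,5-bis(methoxymethoxy)phenol
Conditions: NaBH4, THF/MeOH, 0 °C; neutral work-up, used crude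
Reagents that add atoms: none
Why: Hydride reduction of the aryl aldehyde to the benzylic alcohol with NaBH4, which leaves the MOM acetals untouched.

Step 3
Reactants: 3 2-(hydroxymethyl)-3,5-bis(methoxymethoxy)phenol
Product: 4 3,5-bis(methoxymethoxy)-2-[(4-methylbenzenesulfonyl)methyl]phenol
Conditions: TolSO2Na (1.5 equiv), AcOH (3 equiv), THF/H2O, rt
Reagents that add atoms: sodium p-toluenesulfinate, Cc1ccc(cc1)S(=O)[O-].[Na+]
Why: Acid-promoted SN1-type substitution in which the electron-rich salicyl alcohol ionises under acetic acid buffering and is captured at sulfur by the sulfinate, at an acidity the MOM acetals should tolerate.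

Step 4
Reactants: 5 5-methylhex-4-enoic acid
Product: 6 1-(1H-imidazol-1-yl)-5-methylhex-4-en-1-one
Conditions: CDI (1.05 equiv), CH2Cl2, rt; quick cold-water wash, used fresh
Reagents that add atoms: 1,1'-carbonyldiimidazole (CDI), O=C(n1ccnc1)n1ccnc1
Why: Carboxylic acid activation with carbonyldiimidazole (acyl transfer with loss of CO2 and imidazole) gives the N-acyl imidazole without touching the trisubstituted alkene.

Step 5
Reactants: 4 3,5-bis(methoxymethoxy)-2-[(4-methylbenzenesulfonyl)methyl]phenol; 6 1-(1H-imidazol-1-yl)-5-methylhex-4-en-1-one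
Product: 8 (3R)-5,7-bis(methoxymethoxy)-3-(3-methylbut-2-en-1-yl)-3,4-dihydro-2H-chromen-2-one, via ortho-quinone methide 7 (not isolated)
Conditions: (5aS,10bR)-2-mesityl-5a,10b-dihydro-4H,6H-indeno[2,1-b][1,2,4]triazolo[4,3-d][1,4]oxazin-2-ium tetrafluoroborate (15 mol %), Cs2CO3 (2 equiv), 6 (1.5 equiv), 4 Å MS, THF, 0 °C → rt
Reagents that add atoms: none
Why: Cs2CO3 eliminates p-toluenesulfinate from 4 to give quinone methide 7, while the free carbene displaces imidazole from 6 and the acyl azolium is deprotonated to a Z azolium enolate; the enolate carbon adds to the exocyclic methide carbon (Michael addition, forming C-1''–C-2''), and the phenoxide so formed attacks the acyl azolium, closing the lactone and releasing the carbene. The closest known reaction type is the chiral triazolium-catalysed formal (4+2) annulation of in situ generated ortho-quinone methides with azolium enolates from acyl imidazoles, which gives 3-substituted dihydrocoumarins. The six-membered lactone closes by intramolecular O-acylation (6-exo-trig attack of the phenoxide oxygen on the acyl azolium carbonyl) after the intermolecular C–C bond formation. C-3 of the lactone (C-2'' of the target) is set by the catalyst, whose fused indane shields one face of the planar enolate so that the methide is taken up on the open face, the enantiomer of the salt being chosen to give R. The step needs enantiofacial selectivity and C-alkylation at a single site: the methide CH2 is unsubstituted, so no second stereocentre can arise, the two MOM-oxy groups should give 7 enough lifetime to meet the enolate, and slow release by the heterogeneous carbonate should hold back oligomerisation. Mild carbonate at or below room temperature is chosen so that the acidic C-3 hydrogen of the aryl lactone is not exchanged afterwards.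

Step 6
Reactants: 8 (3R)-5,7-bis(methoxymethoxy)-3-(3-methylbut-2-en-1-yl)-3,4-dihydro-2H-chromen-2-one
Product: 9 (2R)-2-{[2-hydroxy-4,6-bis(methoxymethoxy)phenyl]methyl}-N-methoxy-N,5-dimethylhex-4-enamide
Conditions: MeNH(OMe)·HCl, AlMe3, CH2Cl2, 0 °C → rt; aq. KNaC4H4O6 work-up
Reagents that add atoms: N,O-dimethylhydroxylamine hydrochloride, CNOC.Cl
Why: Weinreb aminolysis of an aryl ester, in which the aluminium amide formed from AlMe3 and the hydroxylamine salt opens the activated lactone at low basicity, so the adjacent stereocentre should be kept while the ring A phenol is freed.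

Step 7
Reactants: 9 (2R)-2-{[2-hydroxy-4,6-bis(methoxymethoxy)phenyl]methyl}-N-methoxy-N,5-dimethylhex-4-enamide
Product: 10 (2R)-N-methoxy-N,5-dimethyl-2-{[2,4,6-tris(methoxymethoxy)phenyl]methyl}hex-4-enamide
Conditions: MOMCl (1.5 equiv), iPr2NEt (2 equiv), CH2Cl2, 0 °C → rt
Reagents that add atoms: chloromethyl methyl ether (MOMCl), COCCl
Why: Williamson-type O-alkylation of the phenol with MOMCl and a hindered amine completes a tris-MOM ring A in which the two remaining aryl C–H positions are equivalent.

Step 8
Reactants: 10 (2R)-N-methoxy-N,5-dimethyl-2-{[2,4,6-tris(methoxymethoxy)phenyl]methyl}hex-4-enamide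
Product: 11 (3R)-6-methyl-3-{[2,4,6-tris(methoxymethoxy)phenyl]methyl}hept-5-en-2-one
Conditions: MeMgBr (2 equiv), THF, 0 °C; aq. NH4Cl
Reagents that add atoms: methylmagnesium bromide, C[Mg]Br
Why: Weinreb ketone synthesis, in which MeMgBr adds once to give a stable magnesium chelate that collapses to the methyl ketone only on quench, so over-addition and enolisation at the α-stereocentre should be avoided.

Step 9
Reactants: 11 (3R)-6-methyl-3-{[2,4,6-tris(methoxymethoxy)phenyl]methyl}hept-5-en-2-one
Product: 12 1,3,5-tris(methoxymethoxy)-2-[(2R)-5-methyl-2-(prop-1-en-2-yl)hex-4-en-1-yl]benzene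
Conditions: Cp2TiMe2 (2.5 equiv), toluene, 65 °C, dark
Reagents that add atoms: bis(cyclopentadienyl)dimethyltitanium (Cp2TiMe2), [CH3-].[CH3-].[Ti+4].c1cc[cH-]c1.c1cc[cH-]c1
Why: Petasis methylenation, in which the titanium methylidene formed thermally from Cp2TiMe2 converts the ketone into the 1,1-disubstituted alkene through an oxatitanacyclobutane under non-basic conditions, so the enolisable stereocentre C-2'' should not be epimerised.

Step 10
Reactants: 13 2-hydroxy-4-methoxybenzaldehyde
Product: 14 4-methoxy-2-(methoxymethoxy)benzaldehyde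
Conditions: MOMCl (1.5 equiv), iPr2NEt (2 equiv), CH2Cl2, 0 °C → reflux
Reagents that add atoms: chloromethyl methyl ether (MOMCl), COCCl
Why: Williamson-type O-alkylation masks the ring B hydroxyl as the same acetal used on ring A, so that one final operation removes all four.

Step 11
Reactants: 14 4-methoxy-2-(methoxymethoxy)benzaldehyde
Product: 15 (2E)-N-methoxy-3-[4-methoxy-2-(methoxymethoxy)phenyl]-N-methylprop-2-enamide
Conditions: (EtO)2P(O)CH2C(O)N(OMe)Me, NaH, THF, 0 °C → rt
Reagents that add atoms: diethyl {2-[methoxy(methyl)amino]-2-oxoethyl}phosphonate, CCOP(=O)(CC(=O)N(C)OC)OCC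
Why: Horner–Wadsworth–Emmons olefination of the aryl aldehyde with the stabilised phosphonate anion should give the E enamide through the thermodynamically favoured elimination pathway.

Step 12
Reactants: 12 1,3,5-tris(methoxymethoxy)-2-[(2R)-5-methyl-2-(prop-1-en-2-yl)hex-4-en-1-yl]benzene; 15 (2E)-N-methoxy-3-[4-methoxy-2-(methoxymethoxy)phenyl]-N-methylprop-2-enamide
Product: 17 (2E)-3-[4-methoxy-2-(methoxymethoxy)phenyl]-1-{2,4,6-tris(methoxymethoxy)-3-[(2R)-5-methyl-2-(prop-1-en-2-yl)hex-4-en-1-yl]phenyl}prop-2-en-1-one, via aryllithium 16 (not isolated)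
Conditions: n-BuLi (1.1 equiv), THF, 0 °C, 1 h; then 15 (1.2 equiv), −78 → 0 °C; aq. NH4Cl
Reagents that add atoms: none
Why: Directed ortho-metalation between two MOM-oxy groups (both open ring positions are equivalent, so one aryllithium should form) followed by 1,2-addition to the Weinreb amide (Weinreb ketone synthesis), whose chelated tetrahedral adduct releases the E-chalcone only on quench, the allylic C-2'' hydrogen being kinetically far less acidic than the doubly flanked aryl hydrogen.

Step 13
Reactants: 17 (2E)-3-[4-methoxy-2-(methoxymethoxy)phenyl]-1-{2,4,6-tris(methoxymethoxy)-3-[(2R)-5-methyl-2-(prop-1-en-2-yl)hex-4-en-1-yl]phenyl}prop-2-en-1-one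
Product: 18 (2E)-3-(2-hydroxy-4-methoxyphenyl)-1-{2,4,6-trihydroxy-3-[(2R)-5-methyl-2-(prop-1-en-2-yl)hex-4-en-1-yl]phenyl}prop-2-en-1-one
Conditions: 3 M aq. HCl, MeOH, rt, stopped at full conversion
Reagents that add atoms: none
Why: Acid-catalysed acetal cleavage (transacetalisation to dimethoxymethane in methanol) frees the four phenols at room temperature, where protonation of the isopropenyl and prenyl alkenes and ring closure of the 2'-hydroxychalcone are expected to be much slower than oxocarbenium formation.

Compound list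
1 | 2,4,6-trihydroxybenzaldehyde | O=Cc1c(O)cc(O)cc1O | starting material
2 | 2-hydroxy-4,6-bis(methoxymethoxy)benzaldehyde | O=Cc1c(O)cc(OCOC)cc1OCOC | intermediate
3 | 2-(hydroxymethyl)-3,5-bis(methoxymethoxy)phenol | OCc1c(O)cc(OCOC)cc1OCOC | intermediate
4 | 3,5-bis(methoxymethoxy)-2-[(4-methylbenzenesulfonyl)methyl]phenol | Cc1ccc(cc1)S(=O)(=O)Cc1c(O)cc(OCOC)cc1OCOC | intermediate
5 | 5-methylhex-4-enoic acid | CC(C)=CCCC(=O)O | starting material
6 | 1-(1H-imidazol-1-yl)-5-methylhex-4-en-1-one | CC(C)=CCCC(=O)n1ccnc1 | intermediate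
7 | 3,5-bis(methoxymethoxy)-6-methylidenecyclohexa-2,4-dien-1-one (ortho-quinone methide) | C=C1C(=O)C=C(OCOC)C=C1OCOC | intermediate (not isolated)
8 | (3R)-5,7-bis(methoxymethoxy)-3-(3-methylbut-2-en-1-yl)-3,4-dihydro-2H-chromen-2-one | O=C1[C@H](CC=C(C)C)Cc2c(OCOC)cc(OCOC)cc2O1 | intermediate
9 | (2R)-2-{[2-hydroxy-4,6-bis(methoxymethoxy)phenyl]methyl}-N-methoxy-N,5-dimethylhex-4-enamide | CON(C)C(=O)[C@H](CC=C(C)C)Cc1c(O)cc(OCOC)cc1OCOC | intermediate
10 | (2R)-N-methoxy-N,5-dimethyl-2-{[2,4,6-tris(methoxymethoxy)phenyl]methyl}hex-4-enamide | CON(C)C(=O)[C@H](CC=C(C)C)Cc1c(OCOC)cc(OCOC)cc1OCOC | intermediate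
11 | (3R)-6-methyl-3-{[2,4,6-tris(methoxymethoxy)phenyl]methyl}hept-5-en-2-one | CC(=O)[C@H](CC=C(C)C)Cc1c(OCOC)cc(OCOC)cc1OCOC | intermediate
12 | 1,3,5-tris(methoxymethoxy)-2-[(2R)-5-methyl-2-(prop-1-en-2-yl)hex-4-en-1-yl]benzene | C=C(C)[C@H](CC=C(C)C)Cc1c(OCOC)cc(OCOC)cc1OCOC | intermediate
13 | 2-hydroxy-4-methoxybenzaldehyde | COc1ccc(C=O)c(O)c1 | starting material
14 | 4-methoxy-2-(methoxymethoxy)benzaldehyde | COCOc1cc(OC)ccc1C=O | intermediate
15 | (2E)-N-methoxy-3-[4-methoxy-2-(methoxymethoxy)phenyl]-N-methylprop-2-enamide | CON(C)C(=O)/C=C/c1ccc(OC)cc1OCOC | intermediate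
16 | {2,4,6-tris(methoxymethoxy)-3-[(2R)-5-methyl-2-(prop-1-en-2-yl)hex-4-en-1-yl]phenyl}lithium | C=C(C)[C@H](CC=C(C)C)Cc1c(OCOC)cc(OCOC)c([Li])c1OCOC | intermediate (not isolated)
17 | (2E)-3-[4-methoxy-2-(methoxymethoxy)phenyl]-1-{2,4,6-tris(methoxymethoxy)-3-[(2R)-5-methyl-2-(prop-1-en-2-yl)hex-4-en-1-yl]phenyl}prop-2-en-1-one | C=C(C)[C@H](CC=C(C)C)Cc1c(OCOC)cc(OCOC)c(C(=O)/C=C/c2ccc(OC)cc2OCOC)c1OCOC | intermediate
18 | (2E)-3-(2-hydroxy-4-methoxyphenyl)-1-{2,4,6-trihydroxy-3-[(2R)-5-methyl-2-(prop-1-en-2-yl)hex-4-en-1-yl]phenyl}prop-2-en-1-one | C=C(C)[C@H](CC=C(C)C)Cc1c(O)cc(O)c(C(=O)/C=C/c2ccc(OC)cc2O)c1O | target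

Total step count: 13
Longest linear sequence: 10 steps (1, 2, 3, 5, 6, 7, 8, 9, 12, 13, from 2,4,6-trihydroxybenzaldehyde)

Steps most likely to fail

Step 5 (annulation).
- What may go wrong: the quinone methide may be consumed by oligomerisation or by the imidazole and sulfinate present before the azolium enolate captures it. Facial discrimination by the catalyst may be insufficient for this unbranched aliphatic enolate. The lactone may lose configuration by base-mediated enolisation.
- Fallback: an auxiliary-controlled alkylation, setting out from 2 and coming back to the route at 10.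
- 2 is alkylated (NaH, MOMCl, DMF, 0 °C) to 2,4,6-tris(methoxymethoxy)benzaldehyde F1.
- Wittig reaction with Ph3P=CHCO2Et (toluene, 80 °C) should give ethyl (2E)-3-[2,4,6-tris(methoxymethoxy)phenyl]prop-2-enoate F2.
- Hydrogenation (H2, 10% Pd/C, EtOAc) should give ethyl 3-[2,4,6-tris(methoxymethoxy)phenyl]propanoate F3.
- Saponification (LiOH, THF/H2O) should give 3-[2,4,6-tris(methoxymethoxy)phenyl]propanoic acid F4.
- The pivaloyl mixed anhydride (Me3CCOCl, Et3N) is treated with the lithium salt of (4R)-4-benzyl-1,3-oxazolidin-2-one to give (4R)-4-benzyl-3-{3-[2,4,6-tris(methoxymethoxy)phenyl]propanoyl}-1,3-oxazolidin-2-one F5.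
- Evans alkylation (NaN(SiMe3)2, prenyl bromide, THF, −78 °C) should give (4R)-4-benzyl-3-[(2R)-5-methyl-2-{[2,4,6-tris(methoxymethoxy)phenyl]methyl}hex-4-enoyl]-1,3-oxazolidin-2-one F6. The chelated Z enolate is alkylated on the face away from the benzyl group, which for the R auxiliary corresponds to 2R.
- Cleavage with LiOH/H2O2 (THF/H2O, 0 °C) should give (2R)-5-methyl-2-{[2,4,6-tris(methoxymethoxy)phenyl]methyl}hex-4-enoic acid F7.
- Coupling with MeNH(OMe)·HCl (EDC·HCl, N-methylmorpholine, CH2Cl2) leads to 10.

Step 13 (global deprotection).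
- What may go wrong: while the last acetals are being cleaved, the acid may promote conjugate ring closure of a ring A hydroxyl onto the enone (chalcone to flavanone isomerisation). It may also promote Markovnikov addition of an ortho hydroxyl to the protonated isopropenyl or prenyl alkene.
- Fallback: exchange of the acetals for silyl ethers without protic acid, setting out from 17 and coming back at 18.
- 17 is treated with TMSOTf and 2,2'-bipyridyl (CH3CN, 0 °C → rt), which should convert the four aryl MOM ethers into the tetrakis(trimethylsilyl) ether of the target F9.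
- F9 is hydrolysed with pH 7 phosphate buffer in THF at 0 °C to give 18.

Step 12 (aryllithium acylation).
- What may go wrong: metalation may be incomplete. Proton transfer to the hindered aryllithium, or conjugate addition, may compete with addition to the amide carbonyl.
- Fallback: a stepwise construction of the enone, setting out from 12 (through 16) and from 14 and coming back at 17.
- Aryllithium 16 is quenched with N-methoxy-N-methylacetamide (THF, −78 → 0 °C) to give 1-{2,4,6-tris(methoxymethoxy)-3-[(2R)-5-methyl-2-(prop-1-en-2-yl)hex-4-en-1-yl]phenyl}ethan-1-one F8.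
- Claisen–Schmidt condensation of F8 with aldehyde 14 (KOH, EtOH/H2O, rt) should give 17 as the E isomer; C-2'' carries no acidic hydrogen under these conditions.

Further compounds
F1 | step 5 | 2,4,6-tris(methoxymethoxy)benzaldehyde | O=Cc1c(OCOC)cc(OCOC)cc1OCOC
F2 | step 5 | ethyl (2E)-3-[2,4,6-tris(methoxymethoxy)phenyl]prop-2-enoate | CCOC(=O)/C=C/c1c(OCOC)cc(OCOC)cc1OCOC
F3 | step 5 | ethyl 3-[2,4,6-tris(methoxymethoxy)phenyl]propanoate | CCOC(=O)CCc1c(OCOC)cc(OCOC)cc1OCOC
F4 | step 5 | 3-[2,4,6-tris(methoxymethoxy)phenyl]propanoic acid | OC(=O)CCc1c(OCOC)cc(OCOC)cc1OCOC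
F5 | step 5 | (4R)-4-benzyl-3-{3-[2,4,6-tris(methoxymethoxy)phenyl]propanoyl}-1,3-oxazolidin-2-one | O=C(CCc1c(OCOC)cc(OCOC)cc1OCOC)N1[C@H](Cc2ccccc2)COC1=O
F6 | step 5 | (4R)-4-benzyl-3-[(2R)-5-methyl-2-{[2,4,6-tris(methoxymethoxy)phenyl]methyl}hex-4-enoyl]-1,3-oxazolidin-2-one | O=C([C@H](CC=C(C)C)Cc1c(OCOC)cc(OCOC)cc1OCOC)N1[C@H](Cc2ccccc2)COC1=O
F7 | step 5 | (2R)-5-methyl-2-{[2,4,6-tris(methoxymethoxy)phenyl]methyl}hex-4-enoic acid | OC(=O)[C@H](CC=C(C)C)Cc1c(OCOC)cc(OCOC)cc1OCOC
F8 | step 12 | 1-{2,4,6-tris(methoxymethoxy)-3-[(2R)-5-methyl-2-(prop-1-en-2-yl)hex-4-en-1-yl]phenyl}ethan-1-one | C=C(C)[C@H](CC=C(C)C)Cc1c(OCOC)cc(OCOC)c(C(C)=O)c1OCOC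
F9 | step 13 | (2E)-3-{4-methoxy-2-[(trimethylsilyl)oxy]phenyl}-1-{3-[(2R)-5-methyl-2-(prop-1-en-2-yl)hex-4-en-1-yl]-2,4,6-tris[(trimethylsilyl)oxy]phenyl}prop-2-en-1-one | C=C(C)[C@H](CC=C(C)C)Cc1c(O[Si](C)(C)C)cc(O[Si](C)(C)C)c(C(=O)/C=C/c2ccc(OC)cc2O[Si](C)(C)C)c1O[Si](C)(C)C
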